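**Retrosynthetic overview**

1. The last operations are removal of two MOM ethers and, before that, oxidation of a diaryl carbinol to the benzophenone.
2. The carbinol is cut at the aryl–C(OH) bond into a 6-lithio-7-(methoxymethoxy)-2,2-dimethyl-2H-chromene and 3-(methoxymethoxy)-2-prenylbenzaldehyde.
3. The chromene comes from a chroman-4-ol and that from a chroman-4-one, whose C2–C3 bond is made in the key step: a crossed aldol condensation (Kabbe) of acetone with a 5-bromo-2-hydroxy-4-(methoxymethoxy)acetophenone, closed by oxa-Michael addition.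
4. The ring A aldehyde comes from 3-bromophenol by MOM-directed ortho-lithiation, copper-mediated prenylation and Br-to-CHO exchange.
5. Ring order: both benzene rings are bought (ring A as 3-bromophenol, ring B as 2,4-dihydroxyacetophenone); the pyran ring is the only ring formed, in the aldol step, before the two aryl halves are joined.

Assumption: the target has no stereocentre and is achiral, so no asymmetric step is needed; the racemic carbinol centres formed on the way are removed again.

**Route**

Step 1
Reactants: 1 resacetophenone (1-(2,4-dihydroxyphenyl)ethanone)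
Product: 2 bromoketone 1-(5-bromo-2,4-dihydroxyphenyl)ethanone
Conditions: NBS (1.0 equiv), MeCN, 0 °C → rt
Reagents that add atoms: N-bromosuccinimide, O=C1CCC(=O)N1Br
Why: Electrophilic aromatic bromination goes to C5, the unhindered position para to the chelated 2-OH and ortho to the free 4-OH, as it does for 2,4-dihydroxybenzoic acid and 2,4-dihydroxybenzaldehyde; no stereocentre is formed.

Step 2
Reactants: 2 bromoketone 1-(5-bromo-2,4-dihydroxyphenyl)ethanone
Product: 3 MOM ether 1-[5-bromo-2-hydroxy-4-(methoxymethoxy)phenyl]ethanone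
Conditions: MOMCl (1.1 equiv), K2CO3 (1.5 equiv), acetone, 0 °C → rt
Reagents that add atoms: chloromethyl methyl ether (MOMCl), COCCl
Why: Williamson-type O-alkylation takes only the free 4-OH, because the 2-OH is tied up in a hydrogen bond to the acetyl group and is much less nucleophilic.

Step 3
Reactants: 3 MOM ether 1-[5-bromo-2-hydroxy-4-(methoxymethoxy)phenyl]ethanone; 4 acetone
Product: 7 chromanone 6-bromo-7-(methoxymethoxy)-2,2-dimethylchroman-4-one, via β-hydroxy ketone 5 (not isolated), via enone 6 (not isolated)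
Conditions: acetone (10 equiv), pyrrolidine (1.0 equiv), toluene, rt 16 h, then 80 °C (sealed tube)
Reagents that add atoms: none
Why: In this Kabbe condensation, a pyrrolidine-mediated (enamine/iminium) crossed aldol condensation joins the acetyl CH3 to the acetone carbonyl carbon (the C2–C3 bond), and the ortho-phenol then closes the pyran ring by intramolecular oxa-Michael addition; C2 carries two methyl groups, so no stereocentre arises.

Step 4
Reactants: 7 chromanone 6-bromo-7-(methoxymethoxy)-2,2-dimethylchroman-4-one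
Product: 8 chromanol rac-6-bromo-7-(methoxymethoxy)-2,2-dimethylchroman-4-ol
Conditions: NaBH4 (1.5 equiv), MeOH, 0 °C → rt
Reagents that add atoms: none
Why: Hydride 1,2-reduction of the aryl ketone leaves the aryl bromide and the MOM ether untouched; the new C4 stereocentre forms as a racemate and is removed in step 5.

Step 5
Reactants: 8 chromanol rac-6-bromo-7-(methoxymethoxy)-2,2-dimethylchroman-4-ol
Product: 10 chromene 6-bromo-7-(methoxymethoxy)-2,2-dimethyl-2H-chromene, via mesylate 9 (not isolated)
Conditions: MsCl (1.5 equiv), Et3N (5 equiv), CH2Cl2, 0 °C → 40 °C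
Reagents that add atoms: none
Why: O-sulfonylation followed by base-mediated elimination (E1/E2) of the benzylic mesylate, activated by the para-alkoxy group, gives the conjugated chromene under non-acidic conditions that keep the MOM ether.

Step 6
Reactants: 11 3-bromophenol
Product: 12 MOM ether 1-bromo-3-(methoxymethoxy)benzene
Conditions: MOMCl (1.2 equiv), K2CO3 (2 equiv), acetone, rt
Reagents that add atoms: chloromethyl methyl ether (MOMCl), COCCl
Why: Williamson-type O-alkylation of the phenol installs the group that both protects the oxygen and directs the later metalation.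

Step 7
Reactants: 12 MOM ether 1-bromo-3-(methoxymethoxy)benzene
Product: 15 prenyl arene 1-bromo-3-(methoxymethoxy)-2-(3-methylbut-2-en-1-yl)benzene, via aryllithium 13 (not isolated), via arylcopper 14 (not isolated)
Conditions: LiN(i-Pr)2 (LDA, 1.1 equiv), THF, −78 °C, 1 h; CuBr·SMe2 (1.1 equiv), −78 °C; prenyl bromide (1.3 equiv), −78 °C → 0 °C
Reagents that add atoms: prenyl bromide (1-bromo-3-methylbut-2-ene), CC(C)=CCBr
Why: Directed ortho-metalation removes the most acidic proton, at C2 between OMOM and Br; lithium-to-copper transmetalation at −78 °C prevents aryne formation and gives SN2 allylic substitution at the unhindered CH2 of prenyl bromide.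

Step 8
Reactants: 15 prenyl arene 1-bromo-3-(methoxymethoxy)-2-(3-methylbut-2-en-1-yl)benzene
Product: 18 aldehyde 3-(methoxymethoxy)-2-(3-methylbut-2-en-1-yl)benzaldehyde, via aryllithium 16 (not isolated), via lithium hemiaminolate 17 (not isolated)
Conditions: n-BuLi (1.1 equiv), THF, −78 °C; DMF (2 equiv), −78 → 0 °C; H2O
Reagents that add atoms: N,N-dimethylformamide, CN(C)C=O
Why: Bromine–lithium exchange is fast at −78 °C, and Bouveault formylation of the aryllithium with DMF stops at the tetrahedral adduct, which releases the aldehyde only on aqueous work-up.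

Step 9
Reactants: 10 chromene 6-bromo-7-(methoxymethoxy)-2,2-dimethyl-2H-chromene; 18 aldehyde 3-(methoxymethoxy)-2-(3-methylbut-2-en-1-yl)benzaldehyde
Product: 21 carbinol rac-[7-(methoxymethoxy)-2,2-dimethyl-2H-chromen-6-yl][3-(methoxymethoxy)-2-(3-methylbut-2-en-1-yl)phenyl]methanol, via aryllithium 19 (not isolated), via lithium alkoxide 20 (not isolated)
Conditions: 10, n-BuLi (1.05 equiv), THF, −78 °C, 20 min; then 18, −78 → 0 °C; H2O
Reagents that add atoms: none
Why: Bromine–lithium exchange gives an aryllithium stabilised by chelation to the ortho-OMOM oxygen, which adds 1,2 to the non-enolisable aldehyde; the carbinol stereocentre forms as a racemate and is removed in step 10.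

Step 10
Reactants: 21 carbinol rac-[7-(methoxymethoxy)-2,2-dimethyl-2H-chromen-6-yl][3-(methoxymethoxy)-2-(3-methylbut-2-en-1-yl)phenyl]methanol
Product: 22 ketone [7-(methoxymethoxy)-2,2-dimethyl-2H-chromen-6-yl][3-(methoxymethoxy)-2-(3-methylbut-2-en-1-yl)phenyl]methanone
Conditions: DMP (1.3 equiv), NaHCO3 (3 equiv), CH2Cl2, 0 °C → rt
Reagents that add atoms: none
Why: Buffered Dess–Martin oxidation converts the hindered, acid-sensitive diaryl carbinol into the benzophenone without touching the prenyl or chromene double bonds or the MOM ethers.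

Step 11
Reactants: 22 ketone [7-(methoxymethoxy)-2,2-dimethyl-2H-chromen-6-yl][3-(methoxymethoxy)-2-(3-methylbut-2-en-1-yl)phenyl]methanone
Product: 24 cudraphenone A ((7-hydroxy-2,2-dimethyl-2H-chromen-6-yl)[3-hydroxy-2-(3-methylbut-2-en-1-yl)phenyl]methanone), via mono-MOM ketone 23 (not isolated)
Conditions: HCl (ca. 1 M in MeOH), rt → 40 °C
Reagents that add atoms: none
Why: Acid-catalysed transacetalisation to methanol removes first the MOM group ortho to the carbonyl and then the one on ring A, under dilute, mild conditions that spare the prenyl group and the chromene.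

**Compound list**

1 | resacetophenone, 1-(2,4-dihydroxyphenyl)ethanone | CC(=O)c1ccc(O)cc1O | starting material
2 | 1-(5-bromo-2,4-dihydroxyphenyl)ethanone | CC(=O)c1cc(Br)c(O)cc1O | intermediate
3 | 1-[5-bromo-2-hydroxy-4-(methoxymethoxy)phenyl]ethanone | CC(=O)c1cc(Br)c(OCOC)cc1O | intermediate
4 | acetone | CC(C)=O | starting material
5 | 1-[5-bromo-2-hydroxy-4-(methoxymethoxy)phenyl]-3-hydroxy-3-methylbutan-1-one (aldol adduct) | CC(C)(O)CC(=O)c1cc(Br)c(OCOC)cc1O | intermediate
6 | 1-[5-bromo-2-hydroxy-4-(methoxymethoxy)phenyl]-3-methylbut-2-en-1-one (enone) | CC(C)=CC(=O)c1cc(Br)c(OCOC)cc1O | intermediate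
7 | 6-bromo-7-(methoxymethoxy)-2,2-dimethylchroman-4-one | COCOc1cc2OC(C)(C)CC(=O)c2cc1Br | intermediate
8 | rac-6-bromo-7-(methoxymethoxy)-2,2-dimethylchroman-4-ol (racemate) | COCOc1cc2OC(C)(C)CC(O)c2cc1Br | intermediate
9 | rac-6-bromo-7-(methoxymethoxy)-2,2-dimethylchroman-4-yl methanesulfonate (racemate) | COCOc1cc2OC(C)(C)CC(OS(C)(=O)=O)c2cc1Br | intermediate
10 | 6-bromo-7-(methoxymethoxy)-2,2-dimethyl-2H-chromene | COCOc1cc2OC(C)(C)C=Cc2cc1Br | intermediate
11 | 3-bromophenol | Oc1cccc(Br)c1 | starting material
12 | 1-bromo-3-(methoxymethoxy)benzene | COCOc1cccc(Br)c1 | intermediate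
13 | [2-bromo-6-(methoxymethoxy)phenyl]lithium | [Li]c1c(Br)cccc1OCOC | intermediate
14 | [2-bromo-6-(methoxymethoxy)phenyl]copper | [Cu]c1c(Br)cccc1OCOC | intermediate
15 | 1-bromo-3-(methoxymethoxy)-2-(3-methylbut-2-en-1-yl)benzene | CC(C)=CCc1c(Br)cccc1OCOC | intermediate
16 | [3-(methoxymethoxy)-2-(3-methylbut-2-en-1-yl)phenyl]lithium | [Li]c1cccc(OCOC)c1CC=C(C)C | intermediate
17 | lithium (dimethylamino)[3-(methoxymethoxy)-2-(3-methylbut-2-en-1-yl)phenyl]methanolate (racemate) | CC(C)=CCc1c(OCOC)cccc1C(O[Li])N(C)C | intermediate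
18 | 3-(methoxymethoxy)-2-(3-methylbut-2-en-1-yl)benzaldehyde | CC(C)=CCc1c(OCOC)cccc1C=O | intermediate
19 | [7-(methoxymethoxy)-2,2-dimethyl-2H-chromen-6-yl]lithium | COCOc1cc2OC(C)(C)C=Cc2cc1[Li] | intermediate
20 | lithium alkoxide of carbinol 21 (racemate) | CC(C)=CCc1c(OCOC)cccc1C(O[Li])c1cc2C=CC(C)(C)Oc2cc1OCOC | intermediate
21 | rac-[7-(methoxymethoxy)-2,2-dimethyl-2H-chromen-6-yl][3-(methoxymethoxy)-2-(3-methylbut-2-en-1-yl)phenyl]methanol (racemate) | CC(C)=CCc1c(OCOC)cccc1C(O)c1cc2C=CC(C)(C)Oc2cc1OCOC | intermediate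
22 | [7-(methoxymethoxy)-2,2-dimethyl-2H-chromen-6-yl][3-(methoxymethoxy)-2-(3-methylbut-2-en-1-yl)phenyl]methanone | CC(C)=CCc1c(OCOC)cccc1C(=O)c1cc2C=CC(C)(C)Oc2cc1OCOC | intermediate
23 | (7-hydroxy-2,2-dimethyl-2H-chromen-6-yl)[3-(methoxymethoxy)-2-(3-methylbut-2-en-1-yl)phenyl]methanone | CC(C)=CCc1c(OCOC)cccc1C(=O)c1cc2C=CC(C)(C)Oc2cc1O | intermediate
24 | cudraphenone A, (7-hydroxy-2,2-dimethyl-2H-chromen-6-yl)[3-hydroxy-2-(3-methylbut-2-en-1-yl)phenyl]methanone (achiral) | CC(C)=CCc1c(O)cccc1C(=O)c1cc2c(cc1O)OC(C)(C)C=C2 | target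

**Summary**

Total step count: 11.
Longest linear sequence: 8 steps (steps 1 to 5, then 9, 10 and 11, from 1 to 24); the ring A branch (steps 6 to 8) is 3 steps.

**Steps most likely to fail, with fallbacks**

Step 7. The risks are aryne formation from aryllithium 13 if the temperature rises before transmetalation, and SN2′ attack giving the reverse-prenyl isomer. The fallback sets out from 11 and comes back to the route at 15. O-Allylation of 11 (allyl bromide, K2CO3, acetone, reflux) gives allyl 3-bromophenyl ether F1. Thermal aromatic Claisen rearrangement (N,N-diethylaniline, 200 °C) gives mainly 2-allyl-3-bromophenol F2, separated by chromatography from the minor 2-allyl-5-bromophenol F3. MOM protection of F2 (MOMCl, K2CO3, acetone) gives 2-allyl-1-bromo-3-(methoxymethoxy)benzene F4. Olefin cross-metathesis of F4 with 2-methylbut-2-ene (second-generation Grubbs catalyst, CH2Cl2, 40 °C) turns the allyl group into the prenyl group and delivers 15.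

Step 3. The risks are sluggish condensation of the hydrogen-bonded hydroxy ketone, self-condensation of acetone and retro-aldol cleavage. The fallback sets out from 3 and 4 and comes back at 7. Double deprotonation of 3 with LiN(i-Pr)2 (2.2 equiv, THF, −78 °C) gives the dilithium enolate phenoxide of 3 F5. This adds to acetone 4 in a directed aldol addition to give the dilithium aldolate of 5 F6, and aqueous quench gives β-hydroxy ketone 5, this time isolated. HCl in MeOH at reflux dehydrates 5, closes the pyran ring by oxa-Michael addition and removes the MOM group, giving 6-bromo-7-hydroxy-2,2-dimethylchroman-4-one F7. Re-protection of F7 (MOMCl, K2CO3, acetone) gives 7.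

Step 9. The risks are incomplete bromine–lithium exchange, protonation of 19 and slow addition to the ortho-substituted aldehyde. The fallback reverses the polarity of the union; it sets out from 10 and 15 and comes back at 21. Compound 10 is lithiated (n-BuLi, THF, −78 °C) to 19 and formylated with DMF through lithium (dimethylamino)[7-(methoxymethoxy)-2,2-dimethyl-2H-chromen-6-yl]methanolate F8. Aqueous work-up gives 7-(methoxymethoxy)-2,2-dimethyl-2H-chromene-6-carbaldehyde F9. Compound 15 is converted with n-BuLi (THF, −78 °C) into aryllithium 16, which adds to F9 to give alkoxide 20 and, after aqueous quench, 21.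

**Further compounds**

F1 | step 7 | allyl 3-bromophenyl ether | C=CCOc1cccc(Br)c1
F2 | step 7 | 2-allyl-3-bromophenol | C=CCc1c(O)cccc1Br
F3 | step 7 | 2-allyl-5-bromophenol | C=CCc1ccc(Br)cc1O
F4 | step 7 | 2-allyl-1-bromo-3-(methoxymethoxy)benzene | C=CCc1c(OCOC)cccc1Br
F5 | step 3 | dilithium enolate phenoxide of 3 | C=C(O[Li])c1cc(Br)c(OCOC)cc1O[Li]
F6 | step 3 | dilithium aldolate of 5 | CC(C)(O[Li])CC(=O)c1cc(Br)c(OCOC)cc1O[Li]
F7 | step 3 | 6-bromo-7-hydroxy-2,2-dimethylchroman-4-one | CC1(C)CC(=O)c2cc(Br)c(O)cc2O1
F8 | step 9 | lithium (dimethylamino)[7-(methoxymethoxy)-2,2-dimethyl-2H-chromen-6-yl]methanolate | COCOc1cc2OC(C)(C)C=Cc2cc1C(O[Li])N(C)C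
F9 | step 9 | 7-(methoxymethoxy)-2,2-dimethyl-2H-chromene-6-carbaldehyde | COCOc1cc2OC(C)(C)C=Cc2cc1C=O
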